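Atom labels (C1 … C38, O20, O25, O28, O33) count the non-hydrogen atoms of the target in the order in which they appear in its SMILES string.

## Analysis of the target

- The target is a pentacyclic spirotetronate. Ring A (C2–C6, C38) and ring B (C5, C6, C7=C8, C9, C36) form a trans-fused octalin. Ring C (C15, C17=C18, C21, C26, C27) is a cyclohexene, spiro-joined at C27 to the 3-acyl tetronic acid ring D (C27, O28, C29, C31, C32). An eleven-membered carbocycle (C9, C10, C12=C13, C14, C15, C27, C32, C31, C34, C36) ties the two halves together.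
- There are ten stereocentres: C2, C5, C6, C9, C10 and C36 on the decalin half, C15, C21 and C27 on ring C, and the carbinol C23.
- On the decalin, H5 and H6 are trans, and C34 is cis to the C10 side chain, which is the endo Diels–Alder pattern of an E,E-diene and an E-enal. The C2 methyl is cis to H6 and therefore axial, which a tether methyl alone would not deliver in such a cycloaddition.
- On ring C, the C14 and C22 chains both lie on the face of the lactone oxygen O28, and the C16 methyl lies on the face of C32.
- Sensitive groups are the acidic, chelating 3-acyl tetronic acid, the primary allylic alcohol C19–O20, the ring alkenes, and the E-alkene in the medium ring. C21 can epimerise as long as C18 is a ketone.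
- The hard points are the two adjacent fully substituted carbons C15 and C27, the quaternary C36 flanked by C5 and C9, and closure of the eleven-membered ring.
- The strategy rests on this: C27 carries O28 and C32 and sits in six-membered ring C para to C18. Ring C is therefore the dearomatised form of a para-substituted phenol whose ipso carbon is C27 and whose oxygen was on C18.

## Retrosynthetic reasoning

**44 ⇐ 43 ⇐ 42.** The O33 methyl ether and the silyl ethers on O20 and O25 are cut last. The tetronic acid and both hydroxyls stay masked through all organometallic and metathesis chemistry, and the forward steps are a fluoride desilylation and an SN2 demethylation by chloride.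

**42 ⇐ 41.** The C12=C13 bond is cut. It is the only bond of the macrocycle that carries no stereocentre and is remote from the quaternary carbons, and its two ends can be carried as plain terminal alkenes (vinyl on C10, allyl on C15). The forward ring-closing metathesis has to deliver the E-alkene in an eleven-membered ring.

**41 ⇐ 40 ⇐ 20 + 39.** The C31–C34 bond is cut. C31 of a tetronate methyl ether is readily lithiated, and C34 of the decalin is a non-enolisable neopentyl aldehyde, so the union is a clean 1,2-addition followed by oxidation. This splits the molecule into spirotetronate 20 and decalin aldehyde 39.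

**20 ⇐ 19 ⇐ 18 ⇐ 17 ⇐ 16.** C19 is cut from C18 (cross-coupling of an enol triflate) and C14 from C15 (conjugate allylation of a β-methyl enone). Doing the allylation last at C15 lets the allyl enter from the O28 face and push the methyl to the C32 face. The enolate that the addition leaves at C17=C18 is exactly the one needed for the triflate, so it is trapped and not regenerated.

**16 ⇐ 11 + 15.** The C21–C22 bond is cut as an enolate alkylation. C21 is alpha-prime to the enone carbonyl, so it is deprotonated regiospecifically. The electrophile 15 brings C23 from the chiral pool, and the alkylation face is again the O28 face.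

**15 ⇐ 14 ⇐ 13 ⇐ 12.** The triflate is traced back through alcohol 14 and silyl ether 13 to lactate ester 12, which supplies C22–C24 with C23 already (R).

**11 ⇐ 10 ⇐ 9 ⇐ 7.** The C15–C16 bond is cut. A catalyst-controlled methyl addition to one enantiotopic arm of achiral dienone 7 makes C27 a stereocentre. Re-oxidation returns the enone with the methyl in place (10), and the other, less substituted arm is then hydrogenated (11).

**7 ⇐ 6 (key disconnection).** The C27–O28 bond is cut. This opens ring D and rearomatises ring C to a phenol bearing an (E)-β-methoxyacrylic acid, in which the carboxyl is held next to the ipso carbon. The forward step has to oxidise the phenol by two electrons and let O28 close the five-membered ring at C27. It delivers ring D at the final oxidation level with O33 already methylated.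

**6 ⇐ 5 ⇐ 3 ⇐ 1 + 2 (+ 4).** The acid is traced back through ester 5 to keto ester 3, made by Claisen condensation of ketone 1 with carbonate 2. Orthoester 4 supplies the enol ether.

**39 ⇐ 38 ⇐ 37 ⇐ 36 ⇐ 35 ⇐ 34 ⇐ 33 ⇐ 32.** These are functional group changes only. The C10 vinyl group comes from a C12 aldehyde, and C34 returns to the aldehyde level. A temporary oxygen on C4 is removed by radical deoxygenation. That oxygen is what makes the next disconnection stereochemically sound.

**32 ⇐ 31.** The C5–C6 and C9–C36 bonds are cut in an intramolecular Diels–Alder reaction that builds rings A and B and four stereocentres at once. A benzoate on C4, trans to the C2 methyl on the nascent ring A, must sit equatorial to avoid allylic strain with the C37 methyl. This forces the C2 methyl axial and fixes the face of the dienophile.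

**31 ⇐ 24 + 29; 29 ⇐ 27 ⇐ 26 ⇐ 25; 24 ⇐ 23 ⇐ 22 ⇐ 21.** The C7–C8 bond of the diene is cut (hydroboration and cross-coupling, stereospecific for E,E). Iodide 29 comes from (S)-citronellal 25, which supplies C2. Alkyne 24 comes from hydroxy ester 21, which supplies C10.

## Alternatives that were turned down

**Alternative 1:** ring B would be closed at C9–C36 by a ring-contracting Ireland–Claisen rearrangement. The silyl ketene acetal of trans-fused lactone A2 (carbonyl C34, ring oxygen on C7, E-alkenyl chain on C7) rearranges on heating to acid A1.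
- For it: the enolate geometry is fixed by the ring, and the C7–O stereocentre is transferred to C9 and C36 in one suprafacial event. Ring A is made beforehand on a cyclohexane, where the axial C2 methyl can be set by classical substrate control. On the decalin stereochemistry it is at least as strong as the cycloaddition used here, and probably stronger.
- Against it: A2 itself needs three ring stereocentres, a C7 carbinol of defined configuration and the C10 centre before the key step. The boat transition state of a lactone needs forcing conditions. The step solves none of the problems of the spiro half (C27, C15, ring D).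
- Comparison: the chosen strategy reaches the complete ring C/D core in four steps at the right oxidation level and makes both carbocycles of the decalin in one step. The C4 oxygen that controls that step is also the group that is removed afterwards.

**Alternative 2:** the macrocycle would be closed through sulfur. The twelve-membered cyclic sulfone A4 (sulfur between C12 and C13) is halogenated in situ and treated with base, and the episulfone loses SO2 to give the C12=C13 alkene of A3 (Ramberg–Bäcklund reaction).
- For it: the ring is first closed at the less strained twelve-membered stage by C–S bond formation. No metathesis catalyst is needed. The E preference of the extrusion under strongly basic conditions may match or exceed that of metathesis.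
- Against it: thiol, leaving group and sulfone have to be installed on two advanced fragments, which costs about five more steps. The strongly basic halogenating medium meets a lactone-type tetronate and a hindered ketone. Alkene geometry in an eleven-membered ring is not assured either.
- Comparison: it addresses the same bond as step 33 here but with more steps and harsher conditions. The chosen route keeps this bond for two alkenes that the fragments already carry. It offers no answer to C27.

**Alternative 3:** the C16 methyl would be brought in as the CH2 of a cyclopropane. Hydroxyl-directed Simmons–Smith cyclopropanation of cyclohexenol A6 gives cyclopropyl carbinol A5 on the face cis to C32. Oxidation and reductive cleavage of the C16–C17 bond would then reveal the quaternary centre.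
- For it: directed cyclopropanation is very reliable, and it forms the congested C15–C16 bond by internal delivery. On this one point it is stronger than the intermolecular conjugate allylation used here (step 12).
- Against it: the C18 carbinol must first be set cis to C32, and oxidation plus regioselective ring-opening follow, three to four extra steps. The C14 chain must already sit on C15, as a protected hydroxyethyl group that still has to become an alkene. C19 and C21 remain to be built.
- Comparison: the chosen sequence makes C15 in one step from the enone and hands on the enolate needed for C19. A sigmatropic fallback is kept in reserve for that step.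

Key step: step 4

Assumptions (remarks on the chemistry):
- The ligand enantiomer in step 5 is taken to deliver methyl to the arm that gives (S)-C27; if the opposite sense is found, the mirror-image ligand is used.
- The (S)-prolinol catalyst in step 21 is taken to give the (S)-benzoate (steric shielding model); if not, its enantiomer is used.

## Route

Step 1
Reactants: 1 4'-hydroxyacetophenone; 2 dimethyl carbonate
Product: 3 methyl 3-(4-hydroxyphenyl)-3-oxopropanoate
Conditions: NaH (3.5 equiv), dimethyl carbonate/THF, 65 °C; then aq. HCl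
Reagents that add atoms: none
Why: Crossed Claisen condensation; the phenoxide–enolate dianion of 1 is acylated by 2 and the product is held as its stabilised enolate, which pulls the equilibrium to 3.

Step 2
Reactants: 3 methyl 3-(4-hydroxyphenyl)-3-oxopropanoate; 4 trimethyl orthoformate
Product: 5 methyl (E)-3-(4-hydroxyphenyl)-3-methoxyacrylate
Conditions: HC(OMe)3, H2SO4 (cat.), MeOH, 50 °C
Reagents that add atoms: none
Why: Acid-catalysed enol etherification through the dimethyl ketal and loss of methanol; under these equilibrating conditions the push–pull alkene settles as the E isomer (methoxy trans to the ester, aryl cis to it), and an orthoester does not alkylate the phenol.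

Step 3
Reactants: 5 methyl (E)-3-(4-hydroxyphenyl)-3-methoxyacrylate
Product: 6 (E)-3-(4-hydroxyphenyl)-3-methoxyacrylic acid
Conditions: LiOH, THF/H2O, 25 °C; then HCl to pH 3, 0 °C
Reagents that add atoms: water, O
Why: Saponification; the β-methoxyacrylate is stable to base, and brief cold acidification avoids hydrolysis of the enol ether and decarboxylation.

Step 4
Reactants: 6 (E)-3-(4-hydroxyphenyl)-3-methoxyacrylic acid
Product: 7 4-methoxy-1-oxaspiro[4.5]deca-3,6,9-triene-2,8-dione
Conditions: graphite anode, Pt cathode, undivided cell, LiClO4 (0.1 M), MeCN/(CF3)2CHOH 9:1, 2,6-lutidine (1 equiv), constant current, 2.2 F mol−1, 0 °C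
Reagents that add atoms: none
Why: Two-electron oxidation of the phenol, the most easily oxidised group of 6, gives a phenoxonium ion with much of its positive charge on the para carbon C27; the carboxylate oxygen O28, held cis to the ring by the E alkene, adds there and loss of a proton leaves dienone 7. The closest known reaction is the anodic (or hypervalent-iodine) dearomative spirolactonisation of 3-(4-hydroxyphenyl)propanoic acids to 1-oxaspiro[4.5]decadienediones. Ring D closes in 5-exo-trig fashion through the C27–O28 bond. No stereocentre is formed: 7 has a mirror plane through C27 and C18, and C27 is only prostereogenic. The step needs oxidation of the phenol in preference to the enol ether and to the product, and ipso capture in preference to ortho or solvent capture; the push–pull β-methoxyacrylate and the phenol-free dienone are harder to oxidise, a five-membered ring can only form at C27, and the fluorinated alcohol stabilises the cation without adding to it. Charge is limited to little more than two electrons per molecule and protons are reduced to hydrogen at the cathode, so the cell can stay undivided.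

Step 5
Reactants: 7 4-methoxy-1-oxaspiro[4.5]deca-3,6,9-triene-2,8-dione
Product: 9 (5S,6R)-4-methoxy-6-methyl-8-[(trimethylsilyl)oxy]-1-oxaspiro[4.5]deca-3,7,9-trien-2-one, via methylzinc enolate 8 (not isolated)
Conditions: Me2Zn (1.5 equiv), Cu(OTf)2 (2 mol%), (S)-1,1'-binaphthalene-2,2'-diyl N,N-bis[(R)-1-phenylethyl]phosphoramidite (4 mol%), toluene, −25 °C; then Me3SiOTf, −25 → 0 °C
Reagents that add atoms: dimethylzinc, C[Zn]C; trimethylsilyl trifluoromethanesulfonate, C[Si](C)(C)OS(=O)(=O)C(F)(F)F
Why: Copper-catalysed enantioselective conjugate addition to a 4,4-disubstituted cyclohexadienone; the chiral catalyst chooses one of the two enantiotopic enone arms and thereby makes C27 a stereocentre, and silylation of the zinc enolate in the flask preserves its regiochemistry. The configuration at C15 (methyl expected cis to O28) does not matter because the next step removes it.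

Step 6
Reactants: 9 (5S,6R)-4-methoxy-6-methyl-8-[(trimethylsilyl)oxy]-1-oxaspiro[4.5]deca-3,7,9-trien-2-one
Product: 10 (5S)-4-methoxy-6-methyl-1-oxaspiro[4.5]deca-3,6,9-triene-2,8-dione
Conditions: Pd(OAc)2 (1.05 equiv), MeCN, 25 °C
Reagents that add atoms: none
Why: Saegusa–Ito oxidation; the silyl enol ether gives a palladium enolate of divalent palladium and β-hydride elimination of H–C15 restores the enone, now bearing the C16 methyl, with C27 (S) as the only stereocentre.

Step 7
Reactants: 10 (5S)-4-methoxy-6-methyl-1-oxaspiro[4.5]deca-3,6,9-triene-2,8-dione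
Product: 11 (5S)-4-methoxy-6-methyl-1-oxaspiro[4.5]deca-3,6-diene-2,8-dione
Conditions: H2 (1 atm), RhCl(PPh3)3 (5 mol%), benzene, 25 °C
Reagents that add atoms: none
Why: Homogeneous hydrogenation with RhCl(PPh3)3 selects by alkene substitution; the 1,2-disubstituted C21=C26 bond is reduced while the trisubstituted C15=C17 enone and the tetronate alkene remain, the selectivity known for one arm of cross-conjugated steroidal dienones.

Step 8
Reactants: 12 methyl (R)-lactate
Product: 13 methyl (2R)-2-[(tert-butyldimethylsilyl)oxy]propanoate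
Conditions: TBSCl, imidazole, DMF, 25 °C
Reagents that add atoms: tert-butyldimethylsilyl chloride, CC(C)(C)[Si](C)(C)Cl
Why: Standard silylation of a secondary alcohol; C23 is untouched.

Step 9
Reactants: 13 methyl (2R)-2-[(tert-butyldimethylsilyl)oxy]propanoate
Product: 14 (2R)-2-[(tert-butyldimethylsilyl)oxy]propan-1-ol
Conditions: iBu2AlH (2.5 equiv), CH2Cl2, −78 → 0 °C
Reagents that add atoms: none
Why: Hydride reduction of the ester to the primary alcohol; the α-silyloxy centre does not epimerise under these non-basic conditions.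

Step 10
Reactants: 14 (2R)-2-[(tert-butyldimethylsilyl)oxy]propan-1-ol
Product: 15 (2R)-2-[(tert-butyldimethylsilyl)oxy]propyl trifluoromethanesulfonate
Conditions: Tf2O, 2,6-lutidine, CH2Cl2, −78 °C; used at once
Reagents that add atoms: trifluoromethanesulfonic anhydride, O=S(=O)(OS(=O)(=O)C(F)(F)F)C(F)(F)F
Why: O-Sulfonylation of the primary alcohol; β-silyloxy primary triflates are known, highly reactive alkylating agents for enolates where the corresponding halides or epoxides are sluggish.

Step 11
Reactants: 11 (5S)-4-methoxy-6-methyl-1-oxaspiro[4.5]deca-3,6-diene-2,8-dione; 15 (2R)-2-[(tert-butyldimethylsilyl)oxy]propyl trifluoromethanesulfonate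
Product: 16 (5S,9R)-9-{(2R)-2-[(tert-butyldimethylsilyl)oxy]propyl}-4-methoxy-6-methyl-1-oxaspiro[4.5]deca-3,6-diene-2,8-dione
Conditions: LiN(iPr)2 (1.05 equiv), THF, −78 °C; then 15, −78 → −40 °C
Reagents that add atoms: none
Why: Kinetic deprotonation of the enone at the alpha-prime carbon C21 gives the cross-conjugated lithium dienolate, which is C-alkylated by the primary triflate (SN2, C23 untouched). The electrophile approaches the face of ring C that carries O28, away from C32 and its overhanging methoxy group, which sets C21 (R) with the side chain cis to O28; the product is not left in equilibrating base.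

Step 12
Reactants: 16 (5S,9R)-9-{(2R)-2-[(tert-butyldimethylsilyl)oxy]propyl}-4-methoxy-6-methyl-1-oxaspiro[4.5]deca-3,6-diene-2,8-dione
Product: 17 (5S,6R,9R)-6-allyl-9-{(2R)-2-[(tert-butyldimethylsilyl)oxy]propyl}-4-methoxy-6-methyl-8-[(trimethylsilyl)oxy]-1-oxaspiro[4.5]deca-3,7-dien-2-one
Conditions: allylSnBu3 (2 equiv), Me3SiOTf (1.5 equiv), CH2Cl2, −78 °C; Et3N quench
Reagents that add atoms: allyltributylstannane, C=CC[Sn](CCCC)(CCCC)CCCC; trimethylsilyl trifluoromethanesulfonate, C[Si](C)(C)OS(=O)(=O)C(F)(F)F
Why: Hosomi–Sakurai-type conjugate allylation promoted by a silyl triflate; the O-silylated enone is attacked at C15 by the allylstannane and the oxygen keeps the silyl group, so the C17=C18 enol ether is formed regiospecifically. The allyl group enters on the O28 face (anti to C32 and its methoxy group), which puts the C16 methyl on the C32 face and sets the quaternary centre C15 (R).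

Step 13
Reactants: 17 (5S,6R,9R)-6-allyl-9-{(2R)-2-[(tert-butyldimethylsilyl)oxy]propyl}-4-methoxy-6-methyl-8-[(trimethylsilyl)oxy]-1-oxaspiro[4.5]deca-3,7-dien-2-one
Product: 18 (5S,6R,9R)-6-allyl-9-{(2R)-2-[(tert-butyldimethylsilyl)oxy]propyl}-4-methoxy-6-methyl-2-oxo-1-oxaspiro[4.5]deca-3,7-dien-8-yl trifluoromethanesulfonate
Conditions: CsF, PhNTf2, 1,2-dimethoxyethane, 25 °C
Reagents that add atoms: N-phenylbis(trifluoromethanesulfonimide), O=S(=O)(N(c1ccccc1)S(=O)(=O)C(F)(F)F)C(F)(F)F
Why: Fluoride cleaves the trimethylsilyl enol ether selectively (the hindered alkyl silyl ether is inert to CsF in an ether solvent) and the caesium enolate is triflated on oxygen with the regiochemistry intact; a known route from silyl enol ethers to enol triflates.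

Step 14
Reactants: 18 (5S,6R,9R)-6-allyl-9-{(2R)-2-[(tert-butyldimethylsilyl)oxy]propyl}-4-methoxy-6-methyl-2-oxo-1-oxaspiro[4.5]deca-3,7-dien-8-yl trifluoromethanesulfonate
Product: 19 (5S,6R,9R)-6-allyl-9-{(2R)-2-[(tert-butyldimethylsilyl)oxy]propyl}-8-(hydroxymethyl)-4-methoxy-6-methyl-1-oxaspiro[4.5]deca-3,7-dien-2-one
Conditions: Bu3SnCH2OH, Pd(PPh3)4 (5 mol%), LiCl (3 equiv), 1,4-dioxane, 95 °C
Reagents that add atoms: (tributylstannyl)methanol, OC[Sn](CCCC)(CCCC)CCCC
Why: Stille coupling of the enol triflate with a hydroxymethylstannane; chloride exchanges the triflate on palladium and speeds transmetalation, and C19 arrives as the allylic alcohol, so no hydride reagent is needed next to the lactone.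

Step 15
Reactants: 19 (5S,6R,9R)-6-allyl-9-{(2R)-2-[(tert-butyldimethylsilyl)oxy]propyl}-8-(hydroxymethyl)-4-methoxy-6-methyl-1-oxaspiro[4.5]deca-3,7-dien-2-one
Product: 20 (5S,6R,9R)-6-allyl-8-{[(tert-butyldimethylsilyl)oxy]methyl}-9-{(2R)-2-[(tert-butyldimethylsilyl)oxy]propyl}-4-methoxy-6-methyl-1-oxaspiro[4.5]deca-3,7-dien-2-one
Conditions: TBSCl, imidazole, CH2Cl2, 25 °C
Reagents that add atoms: tert-butyldimethylsilyl chloride, CC(C)(C)[Si](C)(C)Cl
Why: Silylation of the primary allylic alcohol, so that both hydroxyls carry the same group and the only acidic C–H left is H–C31.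

Step 16
Reactants: 21 methyl (R)-3-hydroxy-2-methylpropanoate
Product: 22 methyl (R)-3-[(tert-butyldimethylsilyl)oxy]-2-methylpropanoate
Conditions: TBSCl, imidazole, CH2Cl2, 25 °C
Reagents that add atoms: tert-butyldimethylsilyl chloride, CC(C)(C)[Si](C)(C)Cl
Why: Standard protection of the primary alcohol; the stereocentre (later C10) is untouched.

Step 17
Reactants: 22 methyl (R)-3-[(tert-butyldimethylsilyl)oxy]-2-methylpropanoate
Product: 23 (R)-3-[(tert-butyldimethylsilyl)oxy]-2-methylpropanal
Conditions: iBu2AlH (1.1 equiv), CH2Cl2, −78 °C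
Reagents that add atoms: none
Why: Partial reduction of the ester through the aluminium hemiacetal, which is stable at −78 °C; the aldehyde is used without chromatography to avoid epimerisation.

Step 18
Reactants: 23 (R)-3-[(tert-butyldimethylsilyl)oxy]-2-methylpropanal
Product: 24 (S)-tert-butyldimethyl[(2-methylbut-3-yn-1-yl)oxy]silane
Conditions: dimethyl (1-diazo-2-oxopropyl)phosphonate, K2CO3, MeOH, 0 → 25 °C
Reagents that add atoms: dimethyl (1-diazo-2-oxopropyl)phosphonate, COP(=O)(OC)C(=[N+]=[N-])C(C)=O
Why: Seyferth–Gilbert homologation in the Ohira–Bestmann variant; the mild carbonate base is known to convert α-branched aldehydes of this type to alkynes without loss of configuration (the descriptor changes from R to S only through the priority rules).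

Step 19
Reactants: 25 (S)-citronellal
Product: 26 (1E,4S)-1-iodo-4,8-dimethylnona-1,7-diene
Conditions: CrCl2 (6 equiv), CHI3 (2 equiv), THF/1,4-dioxane, 0 → 25 °C
Reagents that add atoms: iodoform, IC(I)I
Why: Takai olefination; the geminal dichromium species from iodoform adds to the aldehyde and eliminates anti to give the E-alkenyl iodide, and the β-stereocentre (C2) is not touched.

Step 20
Reactants: 26 (1E,4S)-1-iodo-4,8-dimethylnona-1,7-diene
Product: 27 (4S,6E)-7-iodo-4-methylhept-6-enal
Conditions: O3, CH2Cl2/MeOH, −78 °C (Sudan red 7B end-point); then PPh3, → 25 °C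
Reagents that add atoms: ozone, [O-][O+]=O
Why: Ozonolysis with reductive work-up; the electron-rich trisubstituted alkene reacts far faster than the alkenyl iodide, and the dye end-point stops the reaction before the iodide is attacked.

Step 21
Reactants: 27 (4S,6E)-7-iodo-4-methylhept-6-enal
Product: 29 (2E,4S,6R,8E)-9-iodo-2,6-dimethyl-1-oxonona-2,8-dien-4-yl benzoate, via α-benzoyloxy aldehyde 28 (not isolated)
Conditions: (S)-2-[diphenyl(trimethylsilyloxy)methyl]pyrrolidine (10 mol%), (PhCO2)2, hydroquinone (10 mol%), THF, 0 → 25 °C; extractive work-up; then Ph3P=C(CH3)CHO, toluene, 70 °C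
Reagents that add atoms: dibenzoyl peroxide, O=C(OOC(=O)c1ccccc1)c1ccccc1; 2-(triphenylphosphoranylidene)propanal, CC(C=O)=P(c1ccccc1)(c1ccccc1)c1ccccc1
Why: Enamine catalysis; the prolinol silyl ether shields one face of the enamine of 27 and the peroxide transfers a benzoyloxy group to C4 under catalyst control (the remote C2 centre has little influence). The labile aldehyde 28 is olefinated at once by the stabilised formyl ylide (Wittig reaction), which gives the E-2-methyl enal.

Step 22
Reactants: 24 (S)-tert-butyldimethyl[(2-methylbut-3-yn-1-yl)oxy]silane; 29 (2E,4S,6R,8E)-9-iodo-2,6-dimethyl-1-oxonona-2,8-dien-4-yl benzoate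
Product: 31 (2E,4S,6R,8E,10E,12S)-13-[(tert-butyldimethylsilyl)oxy]-2,6,12-trimethyl-1-oxotrideca-2,8,10-trien-4-yl benzoate, via alkenylborane 30 (not isolated)
Conditions: 24, (c-C6H11)2BH [from BH3·SMe2 and cyclohexene], THF, 0 °C; then 29, Pd(dppf)Cl2 (5 mol%), AsPh3, Cs2CO3, DMF/H2O, 25 °C
Reagents that add atoms: none
Why: syn-Hydroboration of the terminal alkyne gives the E-alkenylborane, and Suzuki–Miyaura coupling with the E-alkenyl iodide retains both geometries, so the E,E-diene forms stereospecifically; the carbonate base at room temperature leaves the benzoate and the enal intact.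

Step 23
Reactants: 31 (2E,4S,6R,8E,10E,12S)-13-[(tert-butyldimethylsilyl)oxy]-2,6,12-trimethyl-1-oxotrideca-2,8,10-trien-4-yl benzoate
Product: 32 (1R,2S,4aS,6R,8S,8aR)-8-(benzoyloxy)-2-{(2S)-1-[(tert-butyldimethylsilyl)oxy]propan-2-yl}-1,6-dimethyl-1,2,4a,5,6,7,8,8a-octahydronaphthalene-1-carbaldehyde
Conditions: Me2AlCl (1.5 equiv), CH2Cl2, −78 → −30 °C
Reagents that add atoms: none
Why: Lewis acid-promoted intramolecular Diels–Alder reaction of an E,E-diene with an E-2-methyl enal; the aluminium-bound formyl group is endo, which gives the trans ring fusion and places C34 cis to the C10 chain (C5, C6, C9 and C36 are set together). The C4 benzoate stays equatorial, anti to the forming C5–C6 bond, because the axial position would clash with the C37 methyl (allylic 1,3-strain); this fixes the face of the dienophile and, since the C2 methyl is trans to the benzoate on the nascent ring A, forces that methyl axial as the target requires.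

Step 24
Reactants: 32 octalin aldehyde benzoate
Product: 33 diol of 32 (C34 aldehyde reduced to CH2OH, C4 benzoate cleaved to OH; all stereocentres as in 32)
Conditions: iBu2AlH (5 equiv), CH2Cl2, −78 → 0 °C
Reagents that add atoms: none
Why: Hydride reduction of the aldehyde and reductive cleavage of the benzoate in one operation; no stereocentre is affected.

Step 25
Reactants: 33 diol
Product: 34 C34-O-tert-butyldimethylsilyl ether of 33 (C4 hydroxyl free)
Conditions: TBSCl (1.05 equiv), imidazole, CH2Cl2, 0 °C
Reagents that add atoms: tert-butyldimethylsilyl chloride, CC(C)(C)[Si](C)(C)Cl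
Why: Selective silylation of the primary hydroxyl in preference to the hindered secondary one on C4.

Step 26
Reactants: 34 mono-silyl ether
Product: 35 O-(C4) S-methyl dithiocarbonate (xanthate) of 34
Conditions: NaH, imidazole (cat.), THF, 0 °C; CS2; then MeI, 25 °C
Reagents that add atoms: carbon disulfide, S=C=S; iodomethane, CI
Why: Standard xanthate formation from the alkoxide, carbon disulfide and iodomethane, in preparation for radical deoxygenation.

Step 27
Reactants: 35 xanthate
Product: 36 tert-butyl{[(1S,2S,4aS,6S,8aR)-2-{(2S)-1-[(tert-butyldimethylsilyl)oxy]propan-2-yl}-1,6-dimethyl-1,2,4a,5,6,7,8,8a-octahydronaphthalen-1-yl]methoxy}dimethylsilane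
Conditions: Bu3SnH, AIBN (cat.), toluene, 110 °C
Reagents that add atoms: none
Why: Barton–McCombie deoxygenation; the secondary C4 radical has no alkene within reach for cyclisation and is reduced by the tin hydride, which removes the control element and leaves C4 as CH2.

Step 28
Reactants: 36 bis-silyl ether
Product: 37 (2S)-2-[(1S,2S,4aS,6S,8aR)-1-(hydroxymethyl)-1,6-dimethyl-1,2,4a,5,6,7,8,8a-octahydronaphthalen-2-yl]propan-1-ol
Conditions: Bu4NF, THF, 25 °C
Reagents that add atoms: none
Why: Fluoride cleavage of both primary silyl ethers.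

Step 29
Reactants: 37 diol
Product: 38 (1S,2S,4aS,6S,8aR)-1,6-dimethyl-2-[(2S)-1-oxopropan-2-yl]-1,2,4a,5,6,7,8,8a-octahydronaphthalene-1-carbaldehyde
Conditions: Dess–Martin periodinane, NaHCO3, CH2Cl2, 0 → 25 °C
Reagents that add atoms: none
Why: Buffered, non-basic oxidation of both primary alcohols; the C10 centre alpha to the new C12 aldehyde is not exposed to base, and C36 is quaternary.

Step 30
Reactants: 38 dialdehyde
Product: 39 (1S,2S,4aS,6S,8aR)-2-[(2R)-but-3-en-2-yl]-1,6-dimethyl-1,2,4a,5,6,7,8,8a-octahydronaphthalene-1-carbaldehyde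
Conditions: Ph3P=CH2 (1.05 equiv; from Ph3PCH3Br, KN(SiMe3)2), THF, −78 → −20 °C
Reagents that add atoms: methylenetriphenylphosphorane, C=P(c1ccccc1)(c1ccccc1)c1ccccc1
Why: Wittig methylenation with one equivalent of ylide at low temperature; the α-branched C12 aldehyde reacts, while the C34 aldehyde on the quaternary carbon, flanked by C5 and C9, is much more hindered and is left for the union.

Step 31
Reactants: 20 spirotetronate fragment; 39 decalin aldehyde
Product: 40 C34 carbinol formed by addition of C31 of 20 to the formyl group of 39 (both C34 epimers)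
Conditions: 20, LiN(iPr)2 (1.1 equiv), THF, −78 °C; then 39, −78 → −40 °C; NH4Cl
Reagents that add atoms: none
Why: The vinylic H–C31 of a 4-methoxyfuranone is the only acidic hydrogen of 20 and is lithiated cleanly; 1,2-addition to the non-enolisable aldehyde forms the C31–C34 bond. The new carbinol centre is removed in the next step, so its configuration is immaterial.

Step 32
Reactants: 40 carbinol
Product: 41 seco ketone (C34 ketone; C10 vinyl and C15 allyl still open)
Conditions: Dess–Martin periodinane, NaHCO3, CH2Cl2, 25 °C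
Reagents that add atoms: none
Why: Oxidation of the allylic, neopentyl carbinol to the 3-acyl tetronate; mild conditions spare the alkenes and silyl ethers.

Step 33
Reactants: 41 seco ketone
Product: 42 macrocycle (target as O33-methyl ether and O20,O25-bis-tert-butyldimethylsilyl ether)
Conditions: second-generation Grubbs catalyst RuCl2(=CHPh)(H2IMes)(PCy3) (10 mol%), CH2Cl2 (2 mM), 40 °C
Reagents that add atoms: none
Why: Ring-closing metathesis of the two terminal alkenes closes the eleven-membered ring with loss of ethene; the ring alkenes and the tetronate alkene are too substituted to compete. The reversible catalyst should favour the less strained E-alkene, as known for eleven-membered rings of related spirotetronates.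

Step 34
Reactants: 42 macrocycle
Product: 43 target O33-methyl ether (O20 and O25 free)
Conditions: HF·pyridine, THF/pyridine, 0 → 25 °C
Reagents that add atoms: none
Why: Buffered fluoride cleavage of the primary allylic and the secondary silyl ether; the acyl tetronate methyl ether is stable to these conditions.

Step 35
Reactants: 43 target O33-methyl ether
Product: 44 target CNP0189906.1
Conditions: LiCl, DMSO, 60 °C; then aq. HCl to pH 3
Reagents that add atoms: none
Why: SN2 demethylation of the vinylogous methyl ester by chloride, the standard unmasking of 3-acyl tetronic acids; no stereocentre is involved and the product is set free on acidification.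

## Compound list

1 | 4'-hydroxyacetophenone | CC(=O)c1ccc(O)cc1 | starting material
2 | dimethyl carbonate | COC(=O)OC | starting material
3 | methyl 3-(4-hydroxyphenyl)-3-oxopropanoate | COC(=O)CC(=O)c1ccc(O)cc1 | intermediate
4 | trimethyl orthoformate | COC(OC)OC | starting material
5 | methyl (E)-3-(4-hydroxyphenyl)-3-methoxyacrylate | COC(=O)/C=C(/OC)c1ccc(O)cc1 | intermediate
6 | (E)-3-(4-hydroxyphenyl)-3-methoxyacrylic acid | O=C(O)/C=C(/OC)c1ccc(O)cc1 | intermediate
7 | 4-methoxy-1-oxaspiro[4.5]deca-3,6,9-triene-2,8-dione | COC1=CC(=O)OC12C=CC(=O)C=C2 | intermediate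
8 | methylzinc enolate (O-bound at C18) of the methyl adduct of 7, (5S,6R) | C[C@@H]1C=C(O[Zn]C)C=C[C@]12OC(=O)C=C2OC | intermediate
9 | (5S,6R)-4-methoxy-6-methyl-8-[(trimethylsilyl)oxy]-1-oxaspiro[4.5]deca-3,7,9-trien-2-one | C[C@@H]1C=C(O[Si](C)(C)C)C=C[C@]12OC(=O)C=C2OC | intermediate
10 | (5S)-4-methoxy-6-methyl-1-oxaspiro[4.5]deca-3,6,9-triene-2,8-dione | CC1=CC(=O)C=C[C@]12OC(=O)C=C2OC | intermediate
11 | (5S)-4-methoxy-6-methyl-1-oxaspiro[4.5]deca-3,6-diene-2,8-dione | CC1=CC(=O)CC[C@]12OC(=O)C=C2OC | intermediate
12 | methyl (R)-lactate | C[C@@H](O)C(=O)OC | starting material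
13 | methyl (2R)-2-[(tert-butyldimethylsilyl)oxy]propanoate | C[C@@H](O[Si](C)(C)C(C)(C)C)C(=O)OC | intermediate
14 | (2R)-2-[(tert-butyldimethylsilyl)oxy]propan-1-ol | C[C@@H](O[Si](C)(C)C(C)(C)C)CO | intermediate
15 | (2R)-2-[(tert-butyldimethylsilyl)oxy]propyl trifluoromethanesulfonate | C[C@@H](O[Si](C)(C)C(C)(C)C)COS(=O)(=O)C(F)(F)F | intermediate
16 | (5S,9R)-9-{(2R)-2-[(tert-butyldimethylsilyl)oxy]propyl}-4-methoxy-6-methyl-1-oxaspiro[4.5]deca-3,6-diene-2,8-dione | CC1=CC(=O)[C@H](C[C@@H](C)O[Si](C)(C)C(C)(C)C)C[C@]12OC(=O)C=C2OC | intermediate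
17 | (5S,6R,9R)-6-allyl-9-{(2R)-2-[(tert-butyldimethylsilyl)oxy]propyl}-4-methoxy-6-methyl-8-[(trimethylsilyl)oxy]-1-oxaspiro[4.5]deca-3,7-dien-2-one | C=CC[C@]1(C)C=C(O[Si](C)(C)C)[C@H](C[C@@H](C)O[Si](C)(C)C(C)(C)C)C[C@]12OC(=O)C=C2OC | intermediate
18 | (5S,6R,9R)-6-allyl-9-{(2R)-2-[(tert-butyldimethylsilyl)oxy]propyl}-4-methoxy-6-methyl-2-oxo-1-oxaspiro[4.5]deca-3,7-dien-8-yl trifluoromethanesulfonate | C=CC[C@]1(C)C=C(OS(=O)(=O)C(F)(F)F)[C@H](C[C@@H](C)O[Si](C)(C)C(C)(C)C)C[C@]12OC(=O)C=C2OC | intermediate
19 | (5S,6R,9R)-6-allyl-9-{(2R)-2-[(tert-butyldimethylsilyl)oxy]propyl}-8-(hydroxymethyl)-4-methoxy-6-methyl-1-oxaspiro[4.5]deca-3,7-dien-2-one | C=CC[C@]1(C)C=C(CO)[C@H](C[C@@H](C)O[Si](C)(C)C(C)(C)C)C[C@]12OC(=O)C=C2OC | intermediate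
20 | (5S,6R,9R)-6-allyl-8-{[(tert-butyldimethylsilyl)oxy]methyl}-9-{(2R)-2-[(tert-butyldimethylsilyl)oxy]propyl}-4-methoxy-6-methyl-1-oxaspiro[4.5]deca-3,7-dien-2-one | C=CC[C@]1(C)C=C(CO[Si](C)(C)C(C)(C)C)[C@H](C[C@@H](C)O[Si](C)(C)C(C)(C)C)C[C@]12OC(=O)C=C2OC | intermediate
21 | methyl (R)-3-hydroxy-2-methylpropanoate | COC(=O)[C@H](C)CO | starting material
22 | methyl (R)-3-[(tert-butyldimethylsilyl)oxy]-2-methylpropanoate | COC(=O)[C@H](C)CO[Si](C)(C)C(C)(C)C | intermediate
23 | (R)-3-[(tert-butyldimethylsilyl)oxy]-2-methylpropanal | O=C[C@H](C)CO[Si](C)(C)C(C)(C)C | intermediate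
24 | (S)-tert-butyldimethyl[(2-methylbut-3-yn-1-yl)oxy]silane | C#C[C@H](C)CO[Si](C)(C)C(C)(C)C | intermediate
25 | (S)-citronellal [(3S)-3,7-dimethyloct-6-enal] | C[C@H](CC=O)CCC=C(C)C | starting material
26 | (1E,4S)-1-iodo-4,8-dimethylnona-1,7-diene | C[C@H](C/C=C/I)CCC=C(C)C | intermediate
27 | (4S,6E)-7-iodo-4-methylhept-6-enal | O=CCC[C@H](C)C/C=C/I | intermediate
28 | (2S,4R,6E)-7-iodo-4-methyl-1-oxohept-6-en-2-yl benzoate | O=C[C@@H](OC(=O)c1ccccc1)C[C@H](C)C/C=C/I | intermediate
29 | (2E,4S,6R,8E)-9-iodo-2,6-dimethyl-1-oxonona-2,8-dien-4-yl benzoate | O=C/C(C)=C/[C@@H](OC(=O)c1ccccc1)C[C@H](C)C/C=C/I | intermediate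
30 | (S,E)-{4-[(tert-butyldimethylsilyl)oxy]-3-methylbut-1-en-1-yl}dicyclohexylborane | C1CCCCC1B(/C=C/[C@H](C)CO[Si](C)(C)C(C)(C)C)C1CCCCC1 | intermediate
31 | (2E,4S,6R,8E,10E,12S)-13-[(tert-butyldimethylsilyl)oxy]-2,6,12-trimethyl-1-oxotrideca-2,8,10-trien-4-yl benzoate | O=C/C(C)=C/[C@@H](OC(=O)c1ccccc1)C[C@H](C)C/C=C/C=C/[C@H](C)CO[Si](C)(C)C(C)(C)C | intermediate
32 | (1R,2S,4aS,6R,8S,8aR)-8-(benzoyloxy)-2-{(2S)-1-[(tert-butyldimethylsilyl)oxy]propan-2-yl}-1,6-dimethyl-1,2,4a,5,6,7,8,8a-octahydronaphthalene-1-carbaldehyde (trans-fused; benzoate equatorial, ring A methyl axial) | C[C@H]1C[C@H](OC(=O)c3ccccc3)[C@@H]2[C@H](C=C[C@@H]([C@H](C)CO[Si](C)(C)C(C)(C)C)[C@@]2(C)C=O)C1 | intermediate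
33 | diol of 32 (C34 CH2OH, C4 OH) | C[C@H]1C[C@H](O)[C@@H]2[C@H](C=C[C@@H]([C@H](C)CO[Si](C)(C)C(C)(C)C)[C@@]2(C)CO)C1 | intermediate
34 | C34-O-tert-butyldimethylsilyl ether of 33 | C[C@H]1C[C@H](O)[C@@H]2[C@H](C=C[C@@H]([C@H](C)CO[Si](C)(C)C(C)(C)C)[C@@]2(C)CO[Si](C)(C)C(C)(C)C)C1 | intermediate
35 | O-(C4) S-methyl dithiocarbonate of 34 | C[C@H]1C[C@H](OC(=S)SC)[C@@H]2[C@H](C=C[C@@H]([C@H](C)CO[Si](C)(C)C(C)(C)C)[C@@]2(C)CO[Si](C)(C)C(C)(C)C)C1 | intermediate
36 | tert-butyl{[(1S,2S,4aS,6S,8aR)-2-{(2S)-1-[(tert-butyldimethylsilyl)oxy]propan-2-yl}-1,6-dimethyl-1,2,4a,5,6,7,8,8a-octahydronaphthalen-1-yl]methoxy}dimethylsilane | C[C@H]1CC[C@@H]2[C@H](C=C[C@@H]([C@H](C)CO[Si](C)(C)C(C)(C)C)[C@@]2(C)CO[Si](C)(C)C(C)(C)C)C1 | intermediate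
37 | (2S)-2-[(1S,2S,4aS,6S,8aR)-1-(hydroxymethyl)-1,6-dimethyl-1,2,4a,5,6,7,8,8a-octahydronaphthalen-2-yl]propan-1-ol | C[C@H]1CC[C@@H]2[C@H](C=C[C@@H]([C@H](C)CO)[C@@]2(C)CO)C1 | intermediate
38 | (1S,2S,4aS,6S,8aR)-1,6-dimethyl-2-[(2S)-1-oxopropan-2-yl]-1,2,4a,5,6,7,8,8a-octahydronaphthalene-1-carbaldehyde | C[C@H]1CC[C@@H]2[C@H](C=C[C@@H]([C@H](C)C=O)[C@@]2(C)C=O)C1 | intermediate
39 | (1S,2S,4aS,6S,8aR)-2-[(2R)-but-3-en-2-yl]-1,6-dimethyl-1,2,4a,5,6,7,8,8a-octahydronaphthalene-1-carbaldehyde | C[C@H]1CC[C@@H]2[C@H](C=C[C@@H]([C@H](C)C=C)[C@@]2(C)C=O)C1 | intermediate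
40 | C34 carbinol (mixture of C34 epimers): C31 of 20 bonded to the carbinol carbon that replaces the formyl group of 39 | C[C@H]1CC[C@@H]2[C@H](C=C[C@@H]([C@H](C)C=C)[C@@]2(C)C(O)C3=C(OC)[C@@]4(C[C@@H](C[C@@H](C)O[Si](C)(C)C(C)(C)C)C(CO[Si](C)(C)C(C)(C)C)=C[C@@]4(C)CC=C)OC3=O)C1 | intermediate
41 | seco ketone (C34 ketone of 40) | C[C@H]1CC[C@@H]2[C@H](C=C[C@@H]([C@H](C)C=C)[C@@]2(C)C(=O)C3=C(OC)[C@@]4(C[C@@H](C[C@@H](C)O[Si](C)(C)C(C)(C)C)C(CO[Si](C)(C)C(C)(C)C)=C[C@@]4(C)CC=C)OC3=O)C1 | intermediate
42 | macrocycle: target as O33-methyl ether and O20,O25-bis(tert-butyldimethylsilyl) ether | C[C@H]1CC[C@@H]2[C@H](C=C[C@H]3[C@H](C)/C=C/C[C@]4(C)C=C(CO[Si](C)(C)C(C)(C)C)[C@H](C[C@@H](C)O[Si](C)(C)C(C)(C)C)C[C@]45OC(=O)C(=C5OC)C(=O)[C@@]23C)C1 | intermediate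
43 | target O33-methyl ether | C[C@H]1CC[C@@H]2[C@H](C=C[C@H]3[C@H](C)/C=C/C[C@]4(C)C=C(CO)[C@H](C[C@@H](C)O)C[C@]45OC(=O)C(=C5OC)C(=O)[C@@]23C)C1 | intermediate
44 | target CNP0189906.1 | C[C@H]1CC[C@@H]2[C@H](C=C[C@H]3[C@H](C)/C=C/C[C@]4(C)C=C(CO)[C@H](C[C@@H](C)O)C[C@]45OC(=O)C(=C5O)C(=O)[C@@]23C)C1 | target

## Step count and least certain steps

Total step count: 35. Longest linear sequence: 17 steps (steps 1–7, 11–15 and 31–35; equally steps 19–35).

**Step 4 (key step).**
- Risk: the phenoxonium ion is intercepted before O28 reaches C27 (phenol–phenol coupling, or anodic attack on the electron-rich enol ether), so charge is consumed without spirocyclisation.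
- Fallback, from ester 5 back to 7: two-electron oxidation with PhI(OAc)2 in MeCN/H2O lets water add at C27 and gives the para-quinol methyl (E)-3-(1-hydroxy-4-oxocyclohexa-2,5-dien-1-yl)-3-methoxyacrylate F1. Its tertiary hydroxyl lies cis to the ester across the E alkene and closes ring D by acid-catalysed lactonisation (TsOH, toluene) with loss of methanol. O28 then comes from water and the ring-forming bond is O28–C29.

**Step 12 (conjugate allylation at C15).**
- Risk: bond formation at a β-carbon next to the fully substituted spiro centre is slow. The silyl-activated enone may then be consumed by 1,2-addition or simply returned, and the facial preference for the O28 face may erode.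
- Fallback, from 16 back to 19, moving the bond formation into a sigmatropic shift:
  - LiCH2OPMB (from Bu3SnCH2OPMB and n-BuLi, CeCl3) adds to the C18 carbonyl anti to the C21 chain and gives tertiary allylic alcohol F2 (C19 already in place, oxygen on the O28 face).
  - Eschenmoser–Claisen rearrangement (MeC(OMe)2NMe2, xylene, 140 °C) delivers C14 to C15 on the face of that oxygen and moves the alkene to C17=C18, giving dimethylamide F3.
  - Cp2Zr(H)Cl reduces the amide to aldehyde F4.
  - Ph3P=CH2 gives allyl compound F5 (the O20 4-methoxybenzyl ether of 19).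
  - DDQ removes the benzyl ether and returns 19.

**Step 23 (intramolecular Diels–Alder reaction).**
- Risk: the axial C2 methyl raises the energy of the desired transition state, so the endo (trans-fused) and facial preferences may erode. Ionisation of the allylic benzoate by the Lewis acid is a lesser risk.
- Fallback, from alkyne 24 and purchased hept-6-yn-1-ol back to 37, putting the methyl in after the cycloaddition:
  - Hydrozirconation–iodination (Cp2Zr(H)Cl, then I2) gives (E)-7-iodohept-6-en-1-ol F6, and Dess–Martin oxidation gives (E)-7-iodohept-6-enal F7.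
  - The conditions of steps 21–25 then give, in turn, enal benzoate F8, triene F9, the cycloadduct F10 without a ring A methyl (no axial substituent is now required), diol F11 and mono-silyl ether F12.
  - Dess–Martin oxidation gives C4 ketone F13.
  - LiN(iPr)2/Me3SiCl followed by Pd(OAc)2 gives the C2=C3 enone F14.
  - Me2CuLi adds axially, trans to the C6–C7 bond, and gives methyl ketone F15 with the axial C2 methyl.
  - Wolff–Kishner reduction (N2H4·H2O, KOH, diethylene glycol, 195 °C), in which the silyl ethers are expected to be lost as well, returns diol 37 (if they survive, 36).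

**Step 33 (ring-closing metathesis).**
- Risk: intermolecular metathesis (dimers) outruns closure of the strained eleven-membered ring, or the ring closes to the Z alkene.
- Fallback, from 20 and 39 back to 42, closing the ring at C31–C34:
  - 20 is lithiated and iodinated (LiN(iPr)2, then I2) to 3-iodotetronate F16.
  - Cross-metathesis of F16 with 39 (same ruthenium catalyst, excess 39) forms the acyclic E C12=C13 alkene under thermodynamic control and gives iodo aldehyde F17.
  - Nozaki–Hiyama–Kishi macrocyclisation (CrCl2, NiCl2 (cat.), DMSO/THF, high dilution) joins C31 to the C34 aldehyde and gives macrocyclic carbinol F18.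
  - Dess–Martin oxidation gives 42.

**Step 11 (alkylation at C21).**
- Risk: SN2 at a β-branched carbon is slow, so O-alkylation or proton exchange between product and enolate (loss of C21 configuration, γ-deprotonation) competes.
- Fallback, from 11 back to 16, using an azaenolate and an epoxide:
  - Me2NNH2 with cat. AcOH gives N,N-dimethylhydrazone F19.
  - LiN(iPr)2 followed by (R)-propylene oxide opens the epoxide at CH2 from the same ring face and gives hydroxy hydrazone F20.
  - Aqueous CuCl2 hydrolyses it to hydroxy enone F21.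
  - TBSOTf/2,6-lutidine gives 16.

## Further compounds

F1 | step 4 | methyl (E)-3-(1-hydroxy-4-oxocyclohexa-2,5-dien-1-yl)-3-methoxyacrylate | COC(=O)/C=C(/OC)C1(O)C=CC(=O)C=C1
F2 | step 12 | tertiary allylic alcohol: C18 carbinol of 16 bearing CH2O(4-methoxybenzyl), hydroxyl on the O28 face | CC1=C[C@@](O)(COCc2ccc(OC)cc2)[C@H](C[C@@H](C)O[Si](C)(C)C(C)(C)C)C[C@]13OC(=O)C=C3OC
F3 | step 12 | N,N-dimethylamide: C15 quaternary with CH2C(=O)NMe2 in place of allyl, O20 as 4-methoxybenzyl ether | CN(C)C(=O)C[C@]1(C)C=C(COCc2ccc(OC)cc2)[C@H](C[C@@H](C)O[Si](C)(C)C(C)(C)C)C[C@]13OC(=O)C=C3OC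
F4 | step 12 | aldehyde from F3 (C13 formyl) | O=CC[C@]1(C)C=C(COCc2ccc(OC)cc2)[C@H](C[C@@H](C)O[Si](C)(C)C(C)(C)C)C[C@]13OC(=O)C=C3OC
F5 | step 12 | O20 4-methoxybenzyl ether of 19 | C=CC[C@]1(C)C=C(COCc2ccc(OC)cc2)[C@H](C[C@@H](C)O[Si](C)(C)C(C)(C)C)C[C@]13OC(=O)C=C3OC
F6 | step 23 | (E)-7-iodohept-6-en-1-ol | OCCCCC/C=C/I
F7 | step 23 | (E)-7-iodohept-6-enal | O=CCCCC/C=C/I
F8 | step 23 | (2E,4S,8E)-9-iodo-2-methyl-1-oxonona-2,8-dien-4-yl benzoate | O=C/C(C)=C/[C@@H](OC(=O)c1ccccc1)CCC/C=C/I
F9 | step 23 | (2E,4S,8E,10E,12S)-13-[(tert-butyldimethylsilyl)oxy]-2,12-dimethyl-1-oxotrideca-2,8,10-trien-4-yl benzoate | O=C/C(C)=C/[C@@H](OC(=O)c1ccccc1)CCC/C=C/C=C/[C@H](C)CO[Si](C)(C)C(C)(C)C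
F10 | step 23 | analogue of 32 without the ring A methyl | C1C[C@H](OC(=O)c3ccccc3)[C@@H]2[C@H](C=C[C@@H]([C@H](C)CO[Si](C)(C)C(C)(C)C)[C@@]2(C)C=O)C1
F11 | step 23 | analogue of 33 without the ring A methyl | C1C[C@H](O)[C@@H]2[C@H](C=C[C@@H]([C@H](C)CO[Si](C)(C)C(C)(C)C)[C@@]2(C)CO)C1
F12 | step 23 | analogue of 34 without the ring A methyl | C1C[C@H](O)[C@@H]2[C@H](C=C[C@@H]([C@H](C)CO[Si](C)(C)C(C)(C)C)[C@@]2(C)CO[Si](C)(C)C(C)(C)C)C1
F13 | step 23 | C4 ketone from F12 | C1CC(=O)[C@@H]2[C@H](C=C[C@@H]([C@H](C)CO[Si](C)(C)C(C)(C)C)[C@@]2(C)CO[Si](C)(C)C(C)(C)C)C1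
F14 | step 23 | C2=C3 enone from F13 | C1=CC(=O)[C@@H]2[C@H](C=C[C@@H]([C@H](C)CO[Si](C)(C)C(C)(C)C)[C@@]2(C)CO[Si](C)(C)C(C)(C)C)C1
F15 | step 23 | C4 ketone with axial C2 methyl | C[C@H]1CC(=O)[C@@H]2[C@H](C=C[C@@H]([C@H](C)CO[Si](C)(C)C(C)(C)C)[C@@]2(C)CO[Si](C)(C)C(C)(C)C)C1
F16 | step 33 | 3-iodo derivative of 20 (iodine on C31) | C=CC[C@]1(C)C=C(CO[Si](C)(C)C(C)(C)C)[C@H](C[C@@H](C)O[Si](C)(C)C(C)(C)C)C[C@]12OC(=O)C(I)=C2OC
F17 | step 33 | acyclic E-alkene from cross-metathesis of F16 and 39 (C34 aldehyde, C31 iodide) | C[C@H]1CC[C@@H]2[C@H](C=C[C@@H]([C@H](C)/C=C/C[C@]3(C)C=C(CO[Si](C)(C)C(C)(C)C)[C@H](C[C@@H](C)O[Si](C)(C)C(C)(C)C)C[C@]34OC(=O)C(I)=C4OC)[C@@]2(C)C=O)C1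
F18 | step 33 | macrocyclic C34 carbinol (both epimers), otherwise as 42 | C[C@H]1CC[C@@H]2[C@H](C=C[C@H]3[C@H](C)/C=C/C[C@]4(C)C=C(CO[Si](C)(C)C(C)(C)C)[C@H](C[C@@H](C)O[Si](C)(C)C(C)(C)C)C[C@]45OC(=O)C(=C5OC)C(O)[C@@]23C)C1
F19 | step 11 | N,N-dimethylhydrazone of 11 | CC1=CC(=NN(C)C)CC[C@]12OC(=O)C=C2OC
F20 | step 11 | C21-[(2R)-2-hydroxypropyl] hydrazone | CC1=CC(=NN(C)C)[C@H](C[C@@H](C)O)C[C@]12OC(=O)C=C2OC
F21 | step 11 | (5S,9R)-9-[(2R)-2-hydroxypropyl]-4-methoxy-6-methyl-1-oxaspiro[4.5]deca-3,6-diene-2,8-dione | CC1=CC(=O)[C@H](C[C@@H](C)O)C[C@]12OC(=O)C=C2OC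
A1 | alternative 1 | decalin C34 carboxylic acid with C12 as silyl ether | C[C@H]1CC[C@@H]2[C@H](C=C[C@@H]([C@H](C)CO[Si](C)(C)C(C)(C)C)[C@@]2(C)C(=O)O)C1
A2 | alternative 1 | trans-fused six-membered lactone (C34 carbonyl, ring oxygen on C7, E-alkenyl chain on C7; C36 configuration not fixed) | C[C@H]1CC[C@@H]2[C@H]([C@H](/C=C/[C@H](C)CO[Si](C)(C)C(C)(C)C)OC(=O)C2C)C1
A3 | alternative 2 | target as tetronate methyl ether and bis(methoxymethyl) ether | C[C@H]1CC[C@@H]2[C@H](C=C[C@H]3[C@H](C)/C=C/C[C@]4(C)C=C(COCOC)[C@H](C[C@@H](C)OCOC)C[C@]45OC(=O)C(=C5OC)C(=O)[C@@]23C)C1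
A4 | alternative 2 | twelve-membered cyclic sulfone (sulfur between C12 and C13) | C[C@H]1CC[C@@H]2[C@H](C=C[C@H]3[C@H](C)CS(=O)(=O)CC[C@]4(C)C=C(COCOC)[C@H](C[C@@H](C)OCOC)C[C@]45OC(=O)C(=C5OC)C(=O)[C@@]23C)C1
A5 | alternative 3 | cyclopropyl carbinol with quaternary C15 | COc1ccc(COCC[C@@]24C[C@H]4[C@@H](O)CC[C@]23OC(=O)C=C3OC)cc1
A6 | alternative 3 | spirotetronate cyclohexenol (C15=C17 alkene, C18 hydroxyl) | COc1ccc(COCCC2=C[C@@H](O)CC[C@]23OC(=O)C=C3OC)cc1
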